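The constants were drawn at random within sensible limits; the flask was simulated.

The solid substrate charged stands throughout in three forms, as solid, as dissolved starting material and as target, and their sum does not change.

    starting material + reagent ⇌ target (K1 = 2400 M⁻¹, k1 = 21 M⁻¹ s⁻¹)
    solid substrate ⇌ starting material, rate k2*(cs2 - [starting material]) while solid is left; crystals form when [starting material] > cs2 (cs2 = 1.4 mM, k2 = 0.11 s⁻¹)
    second substrate + reagent ⇌ second product (K3 = 940 M⁻¹, k3 = 180 M⁻¹ s⁻¹)
    gas ⇌ reagent, rate k4*(csat - [reagent]) (k4 = 0.19 s⁻¹, csat = 0.91 mM)

solid substrate 10 mM; second substrate 1.00 equiv (fed, over 30 s); gas 0.91 mM (held); time 40 min

- as a solid, counted per litre of solution: solid substrate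
- at the start none of reagent is dissolved
- at the start none of the solid substrate is in solution
- what has only dissolved of solid substrate counts as not reacted
- the reaction counts as stopped when no species that holds the solid substrate changes by six tenths of a point or more over the second half of the time
- run time (flask): 40 min

* at 40 min, what has stopped the reaction, if anything has (for what has run out or reacted, a solid counts together with what of it has only dissolved) (forward and back rates have come level / all of the solid substrate has reacted / it is still moving)
* part of the solid substrate that has turned into other species by 40 min (what has only dissolved does not count)
* amount of target at 40 min, in percent of the solid substrate charged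

Two numbers here do not seem to go together. Dissolving has a lifetime of 9.09 s, so the run holds 264 such lifetimes, yet we expect solid at the end. The rate law clears this up: that lifetime belongs to the gap between [starting material] and 1.4 mM, not to the solid. Once the gap has closed, solid leaves as fast as the reaction draws starting material away.

So we count turnovers of the target. Its back lifetime is 114 s, and the run holds 21.0 of them, more than enough for the step to come level. The second product has a shorter back lifetime, 5.22 s, and so balances sooner. The gas can then supply up to 0.173 mM s⁻¹, more than the 0.0268 mM s⁻¹ the target step can take at most, so [reagent] rises to near its saturation value of 0.91 mM.

The balance ratio, [target] over [starting material] with that step level and reagent at saturation, is 2.18. The solution therefore holds 4.46 mM in the two forms together, less than the 10 mM charged, and solid remains. We commit to forward and back rates have come level, with 3.06 mM of target, which gives 30.6% yield and 30.6% conversion.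

The forecast says forward and back rates have come level, with 30.6% conversion (29.5% to 31.5%) and 30.6% target (29.5% to 31.5%): "the system has levelled off with over half the solid undissolved".

The flask gives forward and back rates have come level, with 30.6% conversion and 30.6% target. The conversion was close to that value by 8.29 min, earlier than the 40 min of the run, and at 40.0 min [target] over [starting material] stands at 2.18 against the balance ratio of 2.18. For the neighbour flask with 4.0 mM of solid substrate, the 4.46 mM reckoned for the solution exceeds the charge, and the balance ratio applied to the whole charge gives 68.6% in target. That neighbour flask ends with 0% solid substrate and 68.6% target.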